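The C3, C4 and C6 substituents of the target are all cis ((3S,4S,6S); side-chain centre R), and the endoperoxide and its ring-opened product map onto it without any stereochemical correction.

**Strategy.** The cis pair of two-carbon arms on the 1,2-dioxane ring, the C6 ethyl and the C3 CH2CO2Me, is traced back to one CH=CH bridge. In step 12 a ruthenium carbene and ethylene cut the C5=C6 bridge of a 2,3-dioxabicyclo[2.2.2]oct-5-ene. This turns the bicycle into the monocyclic dioxane with vinyl groups at C3 and C6, cis by construction, beside the C4 ethyl, with no stereocentre touched. The bicyclic peroxide comes from singlet oxygen and an (S)-5-ethyl-1-alkylcyclohexa-1,3-diene whose side chain ends in a silyl ether. Afterwards the C3 vinyl becomes the acetate arm, the C6 vinyl is reduced, and the chain alkene is made last.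

Key step: step 12

Remark: the ethenolysis is run with a phosphine-free ruthenium carbene, because free PCy3 would deoxygenate a strained endoperoxide; sulfone 36 is prepared in two steps (19, 20).

**Route**

Step 1
Reactants: 1 (S)-4-benzyl-1,3-oxazolidin-2-one; 2 butanoyl chloride
Product: 3 (S)-4-benzyl-3-butanoyl-1,3-oxazolidin-2-one
Conditions: Et3N, DMAP (cat.), CH2Cl2, 0 °C → rt
Reagents that add atoms: none
Why: DMAP-catalysed N-acylation of the oxazolidinone by the acid chloride gives the imide needed for auxiliary-controlled alkylation.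

Step 2
Reactants: 3 (S)-4-benzyl-3-butanoyl-1,3-oxazolidin-2-one; 4 allyl iodide
Product: 6 (S)-4-benzyl-3-[(R)-2-ethylpent-4-enoyl]-1,3-oxazolidin-2-one, via sodium Z-enolate 5 (not isolated)
Conditions: NaN(SiMe3)2, THF, −78 °C; then 4, −78 → −45 °C; aq NH4Cl
Reagents that add atoms: none
Why: Evans asymmetric alkylation: the chelated Z-enolate is allylated on the face away from the benzyl group, which sets the (R) centre that carries the ethyl group, and any minor diastereomer is removed by chromatography.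

Step 3
Reactants: 6 (S)-4-benzyl-3-[(R)-2-ethylpent-4-enoyl]-1,3-oxazolidin-2-one
Product: 7 (R)-2-ethylpent-4-en-1-ol
Conditions: LiBH4, MeOH (1 equiv), Et2O, 0 °C
Reagents that add atoms: none
Why: Reductive cleavage of the imide by borohydride attack at the exocyclic carbonyl releases the primary alcohol without touching the α-centre, and the auxiliary is recovered.

Step 4
Reactants: 7 (R)-2-ethylpent-4-en-1-ol
Product: 8 (R)-tert-butyl[(2-ethylpent-4-en-1-yl)oxy]dimethylsilane
Conditions: TBSCl, imidazole, CH2Cl2, rt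
Reagents that add atoms: tert-butyldimethylsilyl chloride, CC(C)(C)[Si](C)(C)Cl
Why: Standard silylation of a primary alcohol gives an ether that tolerates organolithium, chromium, palladium, singlet-oxygen and metathesis conditions.

Step 5
Reactants: 8 (R)-tert-butyl[(2-ethylpent-4-en-1-yl)oxy]dimethylsilane
Product: 10 (R)-tert-butyl[(2-ethyl-5-iodopentyl)oxy]dimethylsilane, via alkylzirconocene chloride 9 (not isolated)
Conditions: Cp2Zr(H)Cl, THF, rt; then I2, 0 °C
Reagents that add atoms: iodine, II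
Why: Hydrozirconation places zirconium on the terminal carbon of the monosubstituted alkene, and iodinolysis of the C–Zr bond gives the primary iodide.

Step 6
Reactants: 11 (E)-pent-2-enal; 12 tert-butyl 3-oxobutanoate
Product: 15 (R)-5-ethylcyclohex-2-en-1-one, via Michael adduct 13 (not isolated), via keto aldehyde 14 (not isolated)
Conditions: (S)-2-[bis(3,5-bis(trifluoromethyl)phenyl)(trimethylsilyloxy)methyl]pyrrolidine (10 mol%), toluene, rt; then p-TsOH·H2O, toluene, 80 °C
Reagents that add atoms: none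
Why: Iminium-catalysed Michael addition, in which the silyloxydiarylmethyl group of the (S)-amine blocks one face of the E-iminium ion so that the ketoester adds to the Re face of C3 of the enal and sets the (R) centre; acid then removes the tert-butyl ester, the β-keto acid decarboxylates, and aldol condensation of the methyl ketone onto the aldehyde closes the enone.

Step 7
Reactants: 10 (R)-tert-butyl[(2-ethyl-5-iodopentyl)oxy]dimethylsilane; 15 (R)-5-ethylcyclohex-2-en-1-one
Product: 17 (5R)-1-[(R)-5-(tert-butyldimethylsilyloxy)-4-ethylpentyl]-5-ethylcyclohex-2-en-1-ol (both C1 epimers), via alkyllithium 16 (not isolated)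
Conditions: 10, t-BuLi (2.1 equiv), Et2O/pentane, −78 °C; then 15, −78 → 0 °C; aq NH4Cl
Reagents that add atoms: none
Why: Lithium–iodine exchange followed by 1,2-addition of the primary alkyllithium to the enone carbonyl; the new carbinol centre forms unselectively, which does not matter because it becomes sp2 in step 8.

Step 8
Reactants: 17 (5R)-1-[(R)-5-(tert-butyldimethylsilyloxy)-4-ethylpentyl]-5-ethylcyclohex-2-en-1-ol
Product: 18 (S)-3-[(R)-5-(tert-butyldimethylsilyloxy)-4-ethylpentyl]-5-ethylcyclohex-2-en-1-one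
Conditions: pyridinium chlorochromate (C5H5NH[CrO3Cl]), 4 Å molecular sieves, CH2Cl2, rt
Reagents that add atoms: none
Why: Oxidative 1,3-transposition of a tertiary allylic alcohol: the chromate ester undergoes a [3,3] shift and the resulting secondary allylic chromate is oxidised to the β-alkyl enone, with the ethyl-bearing centre remote and untouched.

Step 9
Reactants: 18 (S)-3-[(R)-5-(tert-butyldimethylsilyloxy)-4-ethylpentyl]-5-ethylcyclohex-2-en-1-one
Product: 20 (S)-5-[(R)-5-(tert-butyldimethylsilyloxy)-4-ethylpentyl]-3-ethylcyclohexa-1,5-dien-1-yl trifluoromethanesulfonate, via lithium dienolate 19 (not isolated)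
Conditions: LiN(iPr)2, THF, −78 °C; then PhNTf2, −78 → 0 °C; aq NH4Cl
Reagents that add atoms: N-phenylbis(trifluoromethanesulfonimide), O=S(=O)(N(c1ccccc1)S(=O)(=O)C(F)(F)F)C(F)(F)F
Why: Kinetic deprotonation of the enone at the α'-CH2 next to the ethyl-bearing carbon gives the cross-conjugated dienolate, and O-triflation fixes the 1,3-diene with the alkyl group at its terminus; the stereocentre is β to the carbonyl and cannot enolise.

Step 10
Reactants: 20 (S)-5-[(R)-5-(tert-butyldimethylsilyloxy)-4-ethylpentyl]-3-ethylcyclohexa-1,5-dien-1-yl trifluoromethanesulfonate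
Product: 21 (S)-1-[(R)-5-(tert-butyldimethylsilyloxy)-4-ethylpentyl]-5-ethylcyclohexa-1,3-diene
Conditions: Pd(OAc)2 (cat.), PPh3, HCO2H, Bu3N, DMF, 50 °C
Reagents that add atoms: none
Why: Palladium-catalysed formate reduction of a dienyl triflate (oxidative addition, formate exchange, decarboxylation, C–H reductive elimination) replaces OTf by H without moving the diene or touching C5.

Step 11
Reactants: 21 (S)-1-[(R)-5-(tert-butyldimethylsilyloxy)-4-ethylpentyl]-5-ethylcyclohexa-1,3-diene
Product: 22 (1S,4R,8S)-1-[(R)-5-(tert-butyldimethylsilyloxy)-4-ethylpentyl]-8-ethyl-2,3-dioxabicyclo[2.2.2]oct-5-ene (ethyl syn to the C5=C6 bridge)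
Conditions: O2, hν (visible), 5,10,15,20-tetraphenylporphyrin (cat.), CH2Cl2, −30 °C
Reagents that add atoms: dioxygen, O=O
Why: [4+2] cycloaddition of singlet oxygen to the s-cis diene on the face anti to the pseudoaxial ethyl group should set both bridgeheads and leave ethyl syn to the alkene bridge; the syn adduct is removed by chromatography.

Step 12
Reactants: 22 (1S,4R,8S)-1-[(R)-5-(tert-butyldimethylsilyloxy)-4-ethylpentyl]-8-ethyl-2,3-dioxabicyclo[2.2.2]oct-5-ene; 23 ethylene
Product: 24 (3S,4S,6S)-6-[(R)-5-(tert-butyldimethylsilyloxy)-4-ethylpentyl]-4-ethyl-3,6-divinyl-1,2-dioxane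
Conditions: second-generation Hoveyda–Grubbs catalyst, (H2IMes)Cl2Ru=CH(C6H4-2-OiPr) (5 mol%), ethylene (1 atm), CH2Cl2 (0.01 M), rt
Reagents that add atoms: none
Why: Proposed new method: the ruthenium methylidene formed from the catalyst and ethylene adds [2+2] to the strained cis C5=C6 bridge, the ruthenacyclobutane cycloreverts to open the carbocycle, and a second ethylene releases the other vinyl group and regenerates the methylidene; the closest known reaction type is ring-opening cross-metathesis of carbocyclic bicyclo[2.2.2]octenes with ethylene, together with cross-metathesis of alkenes that carry dialkyl peroxide groups. No ring is closed and no stereocentre is formed; the 3,6-cis relationship is inherited from the bicycle and C4 is untouched. The step needs chemoselectivity for the C=C bridge over the allylic O–O bond, and for monomeric ring opening over oligomerisation. Release of bicyclic strain, high dilution and excess ethylene should favour the monomeric opening, and the two product vinyl groups, each on a branched oxygen-bearing carbon, are poor partners for further metathesis. A phosphine-free carbene is chosen so that no PCy3 is present to deoxygenate the peroxide, and the silyl ether keeps any second alkene out of the flask.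

Step 13
Reactants: 24 (3S,4S,6S)-6-[(R)-5-(tert-butyldimethylsilyloxy)-4-ethylpentyl]-4-ethyl-3,6-divinyl-1,2-dioxane
Product: 26 2-[(3S,4S,6S)-6-[(R)-5-(tert-butyldimethylsilyloxy)-4-ethylpentyl]-4-ethyl-6-vinyl-1,2-dioxan-3-yl]ethan-1-ol, via alkylborane 25 (not isolated)
Conditions: Sia2BH (from BH3·SMe2 and 2-methylbut-2-ene, 1.2 equiv), THF, −10 → 0 °C; then 30% H2O2, aq NaOAc, 0 °C → rt
Reagents that add atoms: hydrogen peroxide, OO
Why: Anti-Markovnikov hydroboration with a bulky dialkylborane should be faster at the C3 vinyl on a methine carbon than at the C6 vinyl on a fully substituted carbon, and oxidation of the C–B bond under weakly basic conditions spares the ring peroxide.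

Step 14
Reactants: 26 2-[(3S,4S,6S)-6-[(R)-5-(tert-butyldimethylsilyloxy)-4-ethylpentyl]-4-ethyl-6-vinyl-1,2-dioxan-3-yl]ethan-1-ol
Product: 28 2-[(3S,4S,6S)-6-[(R)-5-(tert-butyldimethylsilyloxy)-4-ethylpentyl]-4-ethyl-6-vinyl-1,2-dioxan-3-yl]acetic acid, via aldehyde 27 (not isolated)
Conditions: TEMPO (cat.), PhI(OAc)2, MeCN/H2O, rt
Reagents that add atoms: water, O
Why: Oxoammonium oxidation takes the primary alcohol to the aldehyde and its hydrate on to the acid, under conditions to which the alkene, silyl ether and peroxide are inert.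

Step 15
Reactants: 28 2-[(3S,4S,6S)-6-[(R)-5-(tert-butyldimethylsilyloxy)-4-ethylpentyl]-4-ethyl-6-vinyl-1,2-dioxan-3-yl]acetic acid
Product: 29 methyl 2-[(3S,4S,6S)-6-[(R)-5-(tert-butyldimethylsilyloxy)-4-ethylpentyl]-4-ethyl-6-vinyl-1,2-dioxan-3-yl]acetate
Conditions: TMSCHN2, MeOH/toluene, 0 °C
Reagents that add atoms: (trimethylsilyl)diazomethane, C[Si](C)(C)C=[N+]=[N-]
Why: Esterification with a diazoalkane proceeds by proton transfer and O-alkylation under neutral conditions, which avoids base-induced β-elimination of the peroxide.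

Step 16
Reactants: 29 methyl 2-[(3S,4S,6S)-6-[(R)-5-(tert-butyldimethylsilyloxy)-4-ethylpentyl]-4-ethyl-6-vinyl-1,2-dioxan-3-yl]acetate
Product: 30 methyl 2-[(3S,4S,6S)-6-[(R)-5-(tert-butyldimethylsilyloxy)-4-ethylpentyl]-4,6-diethyl-1,2-dioxan-3-yl]acetate
Conditions: KO2CN=NCO2K, AcOH, MeOH/CH2Cl2, 0 °C → rt
Reagents that add atoms: none
Why: Diimide reduction transfers H2 to the terminal vinyl group through a concerted cyclic transition state and does not reduce O–O bonds or esters.

Step 17
Reactants: 30 methyl 2-[(3S,4S,6S)-6-[(R)-5-(tert-butyldimethylsilyloxy)-4-ethylpentyl]-4,6-diethyl-1,2-dioxan-3-yl]acetate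
Product: 31 methyl 2-[(3S,4S,6S)-4,6-diethyl-6-[(R)-4-ethyl-5-hydroxypentyl]-1,2-dioxan-3-yl]acetate
Conditions: HF·pyridine, pyridine, THF, 0 °C → rt
Reagents that add atoms: none
Why: Fluoride cleavage of the primary silyl ether under mildly acidic conditions leaves the peroxide and the base-sensitive β-peroxy ester intact.

Step 18
Reactants: 31 methyl 2-[(3S,4S,6S)-4,6-diethyl-6-[(R)-4-ethyl-5-hydroxypentyl]-1,2-dioxan-3-yl]acetate
Product: 32 methyl 2-[(3S,4S,6S)-4,6-diethyl-6-[(R)-4-ethyl-5-oxopentyl]-1,2-dioxan-3-yl]acetate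
Conditions: Dess–Martin periodinane, CH2Cl2, rt
Reagents that add atoms: none
Why: Dess–Martin oxidation gives the α-branched aldehyde under neutral conditions that should not epimerise it; it is used at once.

Step 19
Reactants: 33 1-phenyl-1H-tetrazole-5-thiol; 34 1-bromopropane
Product: 35 1-phenyl-5-(propylsulfanyl)-1H-tetrazole
Conditions: K2CO3, acetone, reflux
Reagents that add atoms: none
Why: SN2 S-alkylation of the thiolate by a primary bromide.

Step 20
Reactants: 35 1-phenyl-5-(propylsulfanyl)-1H-tetrazole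
Product: 36 1-phenyl-5-(propylsulfonyl)-1H-tetrazole
Conditions: 30% H2O2, (NH4)6Mo7O24·4H2O (cat.), EtOH, rt
Reagents that add atoms: hydrogen peroxide, OO
Why: Molybdate-catalysed peroxide oxidation takes the sulfide through the sulfoxide to the sulfone.

Step 21
Reactants: 32 methyl 2-[(3S,4S,6S)-4,6-diethyl-6-[(R)-4-ethyl-5-oxopentyl]-1,2-dioxan-3-yl]acetate; 36 1-phenyl-5-(propylsulfonyl)-1H-tetrazole
Product: 38 methyl 2-[(3S,4S,6S)-4,6-diethyl-6-[(4R,5E)-4-ethyloct-5-en-1-yl]-1,2-dioxan-3-yl]acetate, via sulfonyl carbanion 37 (not isolated)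
Conditions: 36, KN(SiMe3)2, DME, −60 °C; then 32, −60 °C → rt; aq NH4Cl
Reagents that add atoms: none
Why: Julia–Kocienski olefination: the metalated tetrazolyl sulfone adds to the aldehyde, Smiles rearrangement and loss of SO2 and tetrazolate give the alkene, E being favoured with potassium in DME, and the pre-formed carbanion is too weak a base to enolise the ester.

**Compound list**

1 | (S)-4-benzyl-1,3-oxazolidin-2-one | O=C1N[C@@H](Cc2ccccc2)CO1 | starting material
2 | butanoyl chloride | CCCC(=O)Cl | starting material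
3 | (S)-4-benzyl-3-butanoyl-1,3-oxazolidin-2-one | CCCC(=O)N1[C@@H](Cc2ccccc2)COC1=O | intermediate
4 | allyl iodide | C=CCI | starting material
5 | sodium Z-enolate of 3 | CC/C=C(\[O-])N1[C@@H](Cc2ccccc2)COC1=O.[Na+] | intermediate
6 | (S)-4-benzyl-3-[(R)-2-ethylpent-4-enoyl]-1,3-oxazolidin-2-one | C=CC[C@@H](CC)C(=O)N1[C@@H](Cc2ccccc2)COC1=O | intermediate
7 | (R)-2-ethylpent-4-en-1-ol | OC[C@H](CC)CC=C | intermediate
8 | (R)-tert-butyl[(2-ethylpent-4-en-1-yl)oxy]dimethylsilane | CC(C)(C)[Si](C)(C)OC[C@H](CC)CC=C | intermediate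
9 | chloro[(R)-5-(tert-butyldimethylsilyloxy)-4-ethylpentyl]zirconocene | CC(C)(C)[Si](C)(C)OC[C@H](CC)CCC[Zr](Cl)(C1C=CC=C1)C1C=CC=C1 | intermediate
10 | (R)-tert-butyl[(2-ethyl-5-iodopentyl)oxy]dimethylsilane | CC(C)(C)[Si](C)(C)OC[C@H](CC)CCCI | intermediate
11 | (E)-pent-2-enal | CC/C=C/C=O | starting material
12 | tert-butyl 3-oxobutanoate | CC(=O)CC(=O)OC(C)(C)C | starting material
13 | tert-butyl (3R)-2-acetyl-3-ethyl-5-oxopentanoate (C2 epimers) | CC(=O)C(C(=O)OC(C)(C)C)[C@H](CC)CC=O | intermediate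
14 | (R)-3-ethyl-5-oxohexanal | CC(=O)C[C@H](CC)CC=O | intermediate
15 | (R)-5-ethylcyclohex-2-en-1-one | O=C1C=CC[C@@H](CC)C1 | intermediate
16 | [(R)-5-(tert-butyldimethylsilyloxy)-4-ethylpentyl]lithium | CC(C)(C)[Si](C)(C)OC[C@H](CC)CCC[Li] | intermediate
17 | (5R)-1-[(R)-5-(tert-butyldimethylsilyloxy)-4-ethylpentyl]-5-ethylcyclohex-2-en-1-ol (C1 epimers) | CC(C)(C)[Si](C)(C)OC[C@H](CC)CCCC1(O)C=CC[C@@H](CC)C1 | intermediate
18 | (S)-3-[(R)-5-(tert-butyldimethylsilyloxy)-4-ethylpentyl]-5-ethylcyclohex-2-en-1-one | CC(C)(C)[Si](C)(C)OC[C@H](CC)CCCC1=CC(=O)C[C@@H](CC)C1 | intermediate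
19 | lithium cross-conjugated dienolate of 18 | CC(C)(C)[Si](C)(C)OC[C@H](CC)CCCC1=CC(O[Li])=C[C@@H](CC)C1 | intermediate
20 | (S)-5-[(R)-5-(tert-butyldimethylsilyloxy)-4-ethylpentyl]-3-ethylcyclohexa-1,5-dien-1-yl trifluoromethanesulfonate | CC(C)(C)[Si](C)(C)OC[C@H](CC)CCCC1=CC(OS(=O)(=O)C(F)(F)F)=C[C@@H](CC)C1 | intermediate
21 | (S)-1-[(R)-5-(tert-butyldimethylsilyloxy)-4-ethylpentyl]-5-ethylcyclohexa-1,3-diene | CC(C)(C)[Si](C)(C)OC[C@H](CC)CCCC1=CC=C[C@@H](CC)C1 | intermediate
22 | (1S,4R,8S)-1-[(R)-5-(tert-butyldimethylsilyloxy)-4-ethylpentyl]-8-ethyl-2,3-dioxabicyclo[2.2.2]oct-5-ene | CC(C)(C)[Si](C)(C)OC[C@H](CC)CCC[C@@]1(C=C2)C[C@H](CC)[C@H]2OO1 | intermediate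
23 | ethylene | C=C | starting material
24 | (3S,4S,6S)-6-[(R)-5-(tert-butyldimethylsilyloxy)-4-ethylpentyl]-4-ethyl-3,6-divinyl-1,2-dioxane | CC(C)(C)[Si](C)(C)OC[C@H](CC)CCC[C@@]1(C=C)C[C@H](CC)[C@H](C=C)OO1 | intermediate
25 | bis(3-methylbutan-2-yl)borane adduct at the terminal carbon of the C3 vinyl group of 24 | CC(C)(C)[Si](C)(C)OC[C@H](CC)CCC[C@@]1(C=C)C[C@H](CC)[C@H](CCB(C(C)C(C)C)C(C)C(C)C)OO1 | intermediate
26 | 2-[(3S,4S,6S)-6-[(R)-5-(tert-butyldimethylsilyloxy)-4-ethylpentyl]-4-ethyl-6-vinyl-1,2-dioxan-3-yl]ethan-1-ol | CC(C)(C)[Si](C)(C)OC[C@H](CC)CCC[C@@]1(C=C)C[C@H](CC)[C@H](CCO)OO1 | intermediate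
27 | 2-[(3S,4S,6S)-6-[(R)-5-(tert-butyldimethylsilyloxy)-4-ethylpentyl]-4-ethyl-6-vinyl-1,2-dioxan-3-yl]acetaldehyde | CC(C)(C)[Si](C)(C)OC[C@H](CC)CCC[C@@]1(C=C)C[C@H](CC)[C@H](CC=O)OO1 | intermediate
28 | 2-[(3S,4S,6S)-6-[(R)-5-(tert-butyldimethylsilyloxy)-4-ethylpentyl]-4-ethyl-6-vinyl-1,2-dioxan-3-yl]acetic acid | CC(C)(C)[Si](C)(C)OC[C@H](CC)CCC[C@@]1(C=C)C[C@H](CC)[C@H](CC(=O)O)OO1 | intermediate
29 | methyl 2-[(3S,4S,6S)-6-[(R)-5-(tert-butyldimethylsilyloxy)-4-ethylpentyl]-4-ethyl-6-vinyl-1,2-dioxan-3-yl]acetate | CC(C)(C)[Si](C)(C)OC[C@H](CC)CCC[C@@]1(C=C)C[C@H](CC)[C@H](CC(=O)OC)OO1 | intermediate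
30 | methyl 2-[(3S,4S,6S)-6-[(R)-5-(tert-butyldimethylsilyloxy)-4-ethylpentyl]-4,6-diethyl-1,2-dioxan-3-yl]acetate | CC(C)(C)[Si](C)(C)OC[C@H](CC)CCC[C@@]1(CC)C[C@H](CC)[C@H](CC(=O)OC)OO1 | intermediate
31 | methyl 2-[(3S,4S,6S)-4,6-diethyl-6-[(R)-4-ethyl-5-hydroxypentyl]-1,2-dioxan-3-yl]acetate | OC[C@H](CC)CCC[C@@]1(CC)C[C@H](CC)[C@H](CC(=O)OC)OO1 | intermediate
32 | methyl 2-[(3S,4S,6S)-4,6-diethyl-6-[(R)-4-ethyl-5-oxopentyl]-1,2-dioxan-3-yl]acetate | O=C[C@H](CC)CCC[C@@]1(CC)C[C@H](CC)[C@H](CC(=O)OC)OO1 | intermediate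
33 | 1-phenyl-1H-tetrazole-5-thiol | Sc1nnnn1-c1ccccc1 | starting material
34 | 1-bromopropane | CCCBr | starting material
35 | 1-phenyl-5-(propylsulfanyl)-1H-tetrazole | CCCSc1nnnn1-c1ccccc1 | intermediate
36 | 1-phenyl-5-(propylsulfonyl)-1H-tetrazole | CCCS(=O)(=O)c1nnnn1-c1ccccc1 | intermediate
37 | potassium α-sulfonyl carbanion of 36 | CC[CH-]S(=O)(=O)c1nnnn1-c1ccccc1.[K+] | intermediate
38 | methyl 2-[(3S,4S,6S)-4,6-diethyl-6-[(4R,5E)-4-ethyloct-5-en-1-yl]-1,2-dioxan-3-yl]acetate | CC/C=C/[C@H](CC)CCC[C@@]1(CC)C[C@H](CC)[C@H](CC(=O)OC)OO1 | target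

**Step count.** Total: 21 steps. Longest linear sequence: 18 steps (steps 1–5, 7–18 and 21, from butanoyl chloride).

**Steps most likely to fail**

Step 12 (Proposed new method). The ruthenium carbene, or a divalent ruthenium species formed from it, may attack the strained allylic O–O bond (rearrangement to epoxides or reduction) instead of the alkene, or the bicycle may oligomerise by ring-opening polymerisation. The fallback cuts the bridge oxidatively by known, peroxide-tolerant chemistry. It sets out from 22: ozonolysis (O3, CH2Cl2, −78 °C; then Me2S) should give the cis-3,6-dicarbaldehyde F1, and double Wittig methylenation with salt-free Ph3P=CH2 (THF, −78 °C) returns to the route at 24.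

Step 11. The small C5 ethyl group may discriminate poorly between the two faces of the diene, and ene hydroperoxidation may compete. The fallback recycles the wrong facial isomer instead of discarding it. It sets out from 21: after photooxygenation and separation, the syn endoperoxide F2 is reduced with thiourea (MeOH, rt) to the cis-cyclohex-2-ene-1,4-diol F3. Low-valent titanium (TiCl3/LiAlH4, THF) then effects reductive 1,4-elimination of the two hydroxyl groups and comes back to 21 for another pass.

Step 13. The borane may not distinguish the two vinyl groups well enough, or may slowly reduce the O–O bond. The fallback hands site selection to cross-metathesis, where a vinyl group on a fully substituted carbon does not react. It sets out from 24: vinylboronic acid pinacol ester and the second-generation Hoveyda–Grubbs catalyst, (H2IMes)Cl2Ru=CH(C6H4-2-OiPr), in CH2Cl2 at 40 °C should give the C3 (E)-alkenylboronate F4. Oxidation (NaBO3·4H2O, THF/H2O) gives the aldehyde and comes back to the route at 27, which is then oxidised to 28 with NaClO2, NaH2PO4 and 2-methylbut-2-ene.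

**Further compounds**

F1 | step 12 | cis-3,6-dicarbaldehyde: (4S,6S)-6-[(R)-5-(tert-butyldimethylsilyloxy)-4-ethylpentyl]-4-ethyl-1,2-dioxane-3,6-dicarbaldehyde, formyl groups cis to each other and to the C4 ethyl | CC(C)(C)[Si](C)(C)OC[C@H](CC)CCC[C@@]1(C=O)C[C@H](CC)[C@H](C=O)OO1
F2 | step 11 | syn endoperoxide: bridgehead diastereomer of 22 with the ethyl group syn to the O–O bridge | CC(C)(C)[Si](C)(C)OC[C@H](CC)CCC[C@]1(C=C2)C[C@H](CC)[C@@H]2OO1
F3 | step 11 | cis-1-[(R)-5-(tert-butyldimethylsilyloxy)-4-ethylpentyl]-5-ethylcyclohex-2-ene-1,4-diol, both hydroxyl groups on the face of the ethyl group | CC(C)(C)[Si](C)(C)OC[C@H](CC)CCC[C@]1(O)C=C[C@@H](O)[C@@H](CC)C1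
F4 | step 13 | (E)-alkenyl pinacol boronate at the C3 arm of 24, C6 vinyl retained | CC(C)(C)[Si](C)(C)OC[C@H](CC)CCC[C@@]1(C=C)C[C@H](CC)[C@H](/C=C/B2OC(C)(C)C(C)(C)O2)OO1
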